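Ring numbering: the 14-membered carbocycle is counted from the isopropyl-bearing alkene carbon C1 through C2, the oxirane carbons C3 and C4, C5, C6, the C7=C8 alkene and the C9 ketone round to the C14 ketone.
Enabling feature: the ring ketone C9 sits between sp2 carbon C8 of the (7Z)-alkene, which also carries CH2OH, and the unbranched C10H2-C11H2 unit. C9 and its oxygen can therefore be one molecule of CO placed between a C8 alkenyl iodide and a primary C10 alkylborane.
Cuts: first C8-C9 and C9-C10 (carbonylative B-alkyl Suzuki-Miyaura macrocyclisation), then C1=C2 (Horner-Wadsworth-Emmons). This leaves a west C2-C8 epoxy aldehyde/alkenyl iodide from nerol, and an east C10-C14 plus C1 ketophosphonate from a glycolaldehyde ether, cis-2-butene and diethyl isobutylphosphonate.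
Forward order: the oxirane is made first on nerol, the fragments are joined at C1=C2, the C14 ketone is parked as a silylated carbinol, and the 14-membered ring is closed last at C9.
Stereochemistry: C3/C4 come from Sharpless epoxidation of the Z-allylic alcohol (cis-epoxide) and C12/C13 from reagent-controlled (Z)-crotylboration. The 7Z alkene comes from trans-hydrostannation/iodination and is carried with retention, 1E comes from the olefination, and the transient C14 carbinol is erased by oxidation.

Key step: step 19

Remark on the chemistry: drawn as a zigzag along C11-C12-C13-C14, the (12R)-methyl and (13S)-hydroxyl groups of the target lie on the same side (syn). The crotyl donor must therefore be Z-configured, and cis-2-butene is the C4 building block.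
Assumption: the C14 carbinol (30, 31, 33-35), the carbinol and phosphonate carbons of 27 and the phosphonate carbon of 28 are carried as epimer mixtures because these centres are erased later. Their SMILES leave them undefined.

Step 1
Reactants: 1 nerol [(2Z)-3,7-dimethylocta-2,6-dien-1-ol]
Product: 2 (2S,3R)-2,3-epoxynerol = [(2S,3R)-3-methyl-3-(4-methylpent-3-en-1-yl)oxiran-2-yl]methanol (cis-epoxide)
Conditions: Ti(OiPr)4 (5 mol %), L-(+)-diethyl tartrate (7 mol %), t-BuOOH (2 equiv, decane), 4 Å MS, CH2Cl2, −20 °C
Reagents that add atoms: tert-butyl hydroperoxide, CC(C)(C)OO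
Why: Sharpless asymmetric epoxidation touches only the allylic alkene (future C3-C4), the L-(+)-tartrate catalyst delivering oxygen to the face that gives the (2S,3R) epoxide, while the Z geometry of nerol is transferred stereospecifically into the cis relation of the two carbon chains.

Step 2
Reactants: 2 (2S,3R)-2,3-epoxynerol
Product: 3 TBS ether of 2 = tert-butyl(dimethyl){[(2S,3R)-3-methyl-3-(4-methylpent-3-en-1-yl)oxiran-2-yl]methoxy}silane
Conditions: TBSCl (1.2 equiv), imidazole (2 equiv), CH2Cl2, 0 °C to rt
Reagents that add atoms: tert-butyl(chloro)dimethylsilane, CC(C)(C)[Si](C)(C)Cl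
Why: Imidazole-mediated silyl ether protection of the primary alcohol is routine for 2,3-epoxy alcohols, forms no free alkoxide that could start a Payne rearrangement, and shields the future C2 oxygen from the carbonate, organolithium and tin chemistry ahead.

Step 3
Reactants: 3 TBS ether of epoxynerol
Product: 5 3-[(2R,3S)-3-{[(tert-butyldimethylsilyl)oxy]methyl}-2-methyloxiran-2-yl]propanal (C7 aldehyde), via secondary ozonide 4 (not isolated)
Conditions: O3, CH2Cl2, −78 °C; then Me2S, −78 °C to rt
Reagents that add atoms: ozone, [O-][O+]=O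
Why: Ozonolysis with reductive work-up cuts the only alkene left, the electron-rich prenyl double bond, and ends the chain at the C7 aldehyde while oxirane and silyl ether are inert to ozone.

Step 4
Reactants: 5 C7 aldehyde; 6 Ohira-Bestmann reagent [dimethyl (1-diazo-2-oxopropyl)phosphonate]
Product: 7 {[(2S,3R)-3-(but-3-yn-1-yl)-3-methyloxiran-2-yl]methoxy}(tert-butyl)dimethylsilane (terminal C7-C8 alkyne)
Conditions: K2CO3 (2 equiv), MeOH, 0 °C to rt
Reagents that add atoms: none
Why: The Ohira-Bestmann variant of the Seyferth-Gilbert homologation turns enolisable aliphatic aldehydes into terminal alkynes under K2CO3/MeOH, conditions that affect neither the trisubstituted oxirane nor a primary TBS ether, and its diazo carbon becomes C8.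

Step 5
Reactants: 7 terminal alkyne; 8 formaldehyde (used as paraformaldehyde)
Product: 10 5-[(2R,3S)-3-{[(tert-butyldimethylsilyl)oxy]methyl}-2-methyloxiran-2-yl]pent-2-yn-1-ol (epoxy propargylic alcohol), via lithium acetylide 9 (not isolated)
Conditions: n-BuLi (1.1 equiv), THF, −78 °C; (CH2O)n (3 equiv), −78 °C to rt
Reagents that add atoms: n-butyllithium, [Li]CCCC (lithium of 9 only)
Why: Acetylide hydroxymethylation (alkyne deprotonation, then 1,2-addition to formaldehyde released from paraformaldehyde) is standard, and without a Lewis acid the lithium acetylide does not open the hindered oxirane.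

Step 6
Reactants: 10 epoxy propargylic alcohol
Product: 12 (2Z)-5-[(2R,3S)-3-{[(tert-butyldimethylsilyl)oxy]methyl}-2-methyloxiran-2-yl]-2-iodopent-2-en-1-ol, via (Z)-alkenylstannane 11 (not isolated)
Conditions: [Cp*RuCl]4 (2 mol %), Bu3SnH (1.1 equiv, slow addition), CH2Cl2, rt; then I2 (1.1 equiv), 0 °C
Reagents that add atoms: tributyltin hydride, CCCC[SnH](CCCC)CCCC (tin of 11 only); iodine, II
Why: In the ruthenium-catalysed trans-hydrostannation of a propargylic alcohol, a hydrogen bond from the hydroxyl group to the chloride ligand steers tin to the proximal carbon C8 and hydrogen reaches C7 from the opposite side, so tin ends up cis to the C6 chain, and iododestannylation then proceeds with retention to the (Z)-iodide.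

Step 7
Reactants: 12 (Z)-2-iodoallylic alcohol
Product: 13 TBDPS ether of 12 (C2-OTBS, hydroxymethyl as OTBDPS, (Z)-C8 iodide)
Conditions: TBDPSCl (1.1 equiv), imidazole (2 equiv), DMF, 0 °C to rt
Reagents that add atoms: tert-butyl(chloro)diphenylsilane, CC(C)(C)[Si](Cl)(c1ccccc1)c1ccccc1
Why: Silyl ether protection with the bulkier, more acid-stable TBDPS group sets up the TBS/TBDPS differentiation of the next step and gives a hydroxymethyl mask that cannot intercept an acyl-palladium later.

Step 8
Reactants: 13 TBS/TBDPS bis-silyl ether
Product: 14 [(2S,3R)-3-{(3Z)-5-[(tert-butyldiphenylsilyl)oxy]-4-iodopent-3-en-1-yl}-3-methyloxiran-2-yl]methanol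
Conditions: HF·pyridine, excess pyridine, THF, 0 °C
Reagents that add atoms: none
Why: This is a selective desilylation in which pyridine-buffered HF cleaves a primary TBS ether much faster than a primary TBDPS ether, and the buffered medium is mild enough for the trisubstituted oxirane and the alkenyl iodide.

Step 9
Reactants: 14 epoxy alcohol
Product: 15 west fragment, (2R,3R)-3-{(3Z)-5-[(tert-butyldiphenylsilyl)oxy]-4-iodopent-3-en-1-yl}-3-methyloxirane-2-carbaldehyde (same spatial arrangement as 14; the descriptor at C3 changes by CIP priority only)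
Conditions: TEMPO (10 mol %), PhI(OAc)2 (1.2 equiv), CH2Cl2, rt
Reagents that add atoms: none
Why: The oxoammonium-mediated TEMPO/PhI(OAc)2 oxidation stops at the aldehyde, is routinely used on 2,3-epoxy alcohols, and cannot epimerise C3 because an oxirane C-H is not enolised under these near-neutral conditions.

Step 10
Reactants: 16 (tert-butyldimethylsilyloxy)acetaldehyde; 17 (Z)-2-butene (cis-2-butene)
Product: 21 (2S,3R)-1-[(tert-butyldimethylsilyl)oxy]-3-methylpent-4-en-2-ol (syn), via (Z)-crotylpotassium 18 (not isolated), via (Z)-crotyldiisopinocampheylborane 19 (not isolated), via diisopinocampheylborinate ester 20 (not isolated)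
Conditions: KOt-Bu, n-BuLi, 17 (excess), THF, −78 to −45 °C; (−)-Ipc2BOMe [from (+)-α-pinene], −78 °C; BF3·OEt2, then 16, −78 °C; NaOH, H2O2, 0 °C to rt
Reagents that add atoms: potassium tert-butoxide, CC(C)(C)[O-].[K+] (potassium of 18 only); (−)-B-methoxydiisopinocampheylborane, COB([C@@H]1C[C@@H]2C[C@H]([C@H]1C)C2(C)C)[C@@H]1C[C@@H]2C[C@H]([C@H]1C)C2(C)C (boryl group of 19 and 20 only)
Why: In the Brown (Z)-crotylboration the borane made from metalated cis-2-butene reacts through a closed chair transition state that maps the Z geometry onto the 12,13-syn relation, while the isopinocampheyl groups of the (+)-α-pinene series select the aldehyde face that gives the (2S,3R) alcohol, which is (12R,13S) in ring numbering.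

Step 11
Reactants: 21 syn homoallylic alcohol
Product: 22 (3R,4S)-4,5-bis[(tert-butyldimethylsilyl)oxy]-3-methylpent-1-ene
Conditions: TBSCl (1.5 equiv), imidazole (3 equiv), DMAP (cat.), DMF, rt to 40 °C
Reagents that add atoms: tert-butyl(chloro)dimethylsilane, CC(C)(C)[Si](C)(C)Cl
Why: Standard silyl ether protection of the secondary C13 hydroxyl gives a group that survives phosphonate anion, borohydride, borane and palladium chemistry and leaves with fluoride at the end.

Step 12
Reactants: 22 bis-TBS ether
Product: 23 (2S,3R)-2-[(tert-butyldimethylsilyl)oxy]-3-methylpent-4-en-1-ol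
Conditions: CSA (10 mol %), MeOH-CH2Cl2 (1:1), 0 °C
Reagents that add atoms: none
Why: Acid-catalysed methanolysis discriminates sterically between the two TBS ethers of a 1,2-diol, removing the unhindered primary one first (selective desilylation), and nothing else in 22 is acid-sensitive.

Step 13
Reactants: 23 primary alcohol
Product: 24 (2S,3R)-2-[(tert-butyldimethylsilyl)oxy]-3-methylpent-4-enal (C14 aldehyde)
Conditions: TEMPO (10 mol %), PhI(OAc)2 (1.2 equiv), CH2Cl2, rt
Reagents that add atoms: none
Why: The oxoammonium (TEMPO/PhI(OAc)2) oxidation gives the α-silyloxy aldehyde without base, so the C13 centre next to the new carbonyl is not epimerised.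

Step 14
Reactants: 24 C14 aldehyde; 25 diethyl (2-methylpropyl)phosphonate
Product: 27 diethyl [(5S,6R)-5-[(tert-butyldimethylsilyl)oxy]-4-hydroxy-2,6-dimethyloct-7-en-3-yl]phosphonate (epimers at C3 and C4 of the octene chain), via lithiated phosphonate 26 (not isolated)
Conditions: 25 (1.3 equiv), n-BuLi (1.25 equiv), THF, −78 °C; then 24, −78 °C, cold quench
Reagents that add atoms: n-butyllithium, [Li]CCCC (lithium of 26 only)
Why: Addition of an α-lithiated alkylphosphonate to an aldehyde, the first half of the usual two-step β-ketophosphonate synthesis, is reliable at −78 °C; the unstabilised adduct does not eliminate, the cold quench forestalls 1,2-silyl migration, and the two new centres do not matter because one is oxidised and the other becomes sp2.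

Step 15
Reactants: 27 β-hydroxyphosphonate
Product: 28 east fragment, diethyl [(5S,6R)-5-[(tert-butyldimethylsilyl)oxy]-2,6-dimethyl-4-oxooct-7-en-3-yl]phosphonate (α-isopropyl β-ketophosphonate, C10-C14 plus C1)
Conditions: Dess-Martin periodinane (1.3 equiv), CH2Cl2, rt
Reagents that add atoms: none
Why: Dess-Martin oxidation of β-hydroxyphosphonates to β-ketophosphonates is standard, is neutral enough to leave C13 and the TBS ether alone, and does not touch the terminal alkene.

Step 16
Reactants: 15 west fragment (epoxy aldehyde); 28 east fragment (β-ketophosphonate)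
Product: 29 open-chain (1E,7Z)-epoxy enone: C14 ketone conjugated to C1=C2 (isopropyl on C1), (3S,4R)-cis-oxirane, C8 iodide bearing CH2OTBDPS, (12R)-methyl, (13S)-OTBS, terminal C10=C11 vinyl
Conditions: Ba(OH)2 (activated, 0.8 equiv), THF-H2O (40:1), rt
Reagents that add atoms: none
Why: Horner-Wadsworth-Emmons olefination of a stabilised β-ketophosphonate under mild Ba(OH)2 conditions tolerates epoxy aldehydes, silyl ethers and alkenyl iodides, and reversible addition should favour the E-enone in which the conjugated acyl group stands trans to the oxirane, the crowded α-isopropyl branch being the acknowledged weakness of the step.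

Step 17
Reactants: 29 open-chain epoxy enone
Product: 30 C14 allylic alcohol of 29 (both C14 epimers, all else unchanged)
Conditions: NaBH4 (1.5 equiv), CeCl3·7H2O (1.5 equiv), MeOH, −78 to −40 °C
Reagents that add atoms: none
Why: The Luche reduction adds hydride 1,2 to the enone carbonyl at low temperature without disturbing the vinyl oxirane or the iodide, and the new C14 centre needs no control because step 21 oxidises it back.

Step 18
Reactants: 30 C14 allylic alcohol
Product: 31 key-step precursor, C14 triethylsilyl ether of 30 (C8 iodide at one end, vinyl group at the other)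
Conditions: TESCl (2 equiv), imidazole (4 equiv), DMAP (cat.), DMF, rt
Reagents that add atoms: chlorotriethylsilane, CC[Si](Cl)(CC)CC
Why: Silyl ether protection with TESCl/imidazole avoids Lewis-acidic silyl triflates that could open the vinyl oxirane, and installs the one silyl group that can later be removed in the presence of TBS and TBDPS.

Step 19
Reactants: 31 key-step precursor; 32 carbon monoxide
Product: 34 (1E,3S,4R,7Z,12R,13S)-14-membered macrocyclic Z-enone: C9 ketone in place, C8-CH2OTBDPS, C13-OTBS, C14-OTES, via B-alkyl-9-BBN borane 33 (not isolated)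
Conditions: 9-BBN (1.2 equiv), THF, 0 °C to rt; H2O (5 equiv); then syringe-pump addition to Pd(PPh3)4 (15 mol %), K3PO4 (3 equiv), CO (1 atm), THF-benzene, final 1 mM, rt to 45 °C
Reagents that add atoms: 9-borabicyclo[3.3.1]nonane, B1C2CCCC1CCC2 (boron of 33 only)
Why: Proposed new method: 9-BBN should add only to the one monosubstituted alkene, anti-Markovnikov, to put boron on C10 (33); zerovalent palladium then inserts into the C8-I bond, migratory insertion of CO gives the C8-C9 acyl-palladium iodide, phosphate-assisted transmetalation hands over the primary C10 alkyl group, and reductive elimination forms C9-C10. The closest known reactions are the intermolecular carbonylative Suzuki-Miyaura coupling of 1-iodoalkenes with B-alkyl-9-BBN reagents to give enones, the non-carbonylative B-alkyl Suzuki macrocyclisation and the carbonylative Stille macrocyclisation, and only their union in one ring-closing event is new. The 14-membered carbocycle closes end to end, since intramolecular transmetalation creates a 15-membered acyl(alkyl)palladacycle that contracts by reductive elimination while slow addition and millimolar concentration hold back oligomers, and the oxirane is a spectator ring. No stereocentre is created, and the 7Z geometry set in step 6 is carried unchanged because oxidative addition, insertion and elimination all leave the alkene configuration alone, so the less stable Z-enone never has to be reached by equilibration. The step needs CO insertion to outrun direct C8-C10 coupling, which a CO atmosphere, a fast-inserting alkenyl-palladium and a dilution-slowed transmetalation should secure, and it needs palladium to spare the vinyl oxirane, which the much faster oxidative addition of the iodide and the crowding of the trisubstituted C1=C2 alkene between isopropyl and the C14 silyl ether should secure. C14 is present as its TES ether so that 9-BBN finds no carbonyl to reduce, and every hydroxyl group is silylated so that nothing can intercept the acyl-palladium.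

Step 20
Reactants: 34 macrocyclic Z-enone
Product: 35 C14 allylic alcohol of the macrocycle (C13-OTBS and CH2OTBDPS retained)
Conditions: HF·pyridine, excess pyridine, THF, 0 °C
Reagents that add atoms: none
Why: This is a selective desilylation in which a TES ether is far more labile than TBS and TBDPS ethers towards pyridine-buffered HF, and the excess pyridine keeps the medium too weakly acidic to open the vinyl oxirane.

Step 21
Reactants: 35 macrocyclic C14 alcohol
Product: 36 (1E,3S,4R,7Z,12R,13S)-macrocyclic 9,14-dione with C13-OTBS and C8-CH2OTBDPS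
Conditions: Dess-Martin periodinane (1.5 equiv), pyridine (5 equiv), CH2Cl2, 0 °C to rt
Reagents that add atoms: none
Why: Pyridine-buffered Dess-Martin oxidation of the secondary allylic alcohol restores the C14 enone from either epimer, thereby erasing the transient stereocentre, without touching the oxirane, the Z-enone or the adjacent C13 centre.

Step 22
Reactants: 36 bis-silylated dione
Product: 37 target CNP0251075.1, (1E,3S,4R,7Z,12R,13S)-3,4-epoxy-13-hydroxy-8-(hydroxymethyl)-1-isopropyl-4,12-dimethylcyclotetradeca-1,7-diene-9,14-dione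
Conditions: TBAF-AcOH (1:1, 6 equiv), THF, 0 °C to rt
Reagents that add atoms: none
Why: Fluoride-mediated global desilylation with acetic-acid-buffered TBAF removes both the secondary TBS and the primary TBDPS ether while the medium stays near neutral, so that the α-hydroxy ketone is not epimerised or rearranged, the Z-enone is not isomerised and the oxirane is not opened.

Compound list
1 | nerol | CC(C)=CCC/C(C)=C\CO | starting material
2 | (2S,3R)-2,3-epoxynerol | OC[C@@H]1O[C@]1(C)CCC=C(C)C | intermediate
3 | TBS ether of epoxynerol | CC(C)(C)[Si](C)(C)OC[C@@H]1O[C@]1(C)CCC=C(C)C | intermediate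
4 | secondary ozonide of 3 (not isolated) | CC(C)(C)[Si](C)(C)OC[C@@H]1O[C@]1(C)CCC2OOC(C)(C)O2 | intermediate
5 | C7 aldehyde | CC(C)(C)[Si](C)(C)OC[C@@H]1O[C@]1(C)CCC=O | intermediate
6 | Ohira-Bestmann reagent | CC(=O)C(=[N+]=[N-])P(=O)(OC)OC | starting material
7 | terminal C7-C8 alkyne | CC(C)(C)[Si](C)(C)OC[C@@H]1O[C@]1(C)CCC#C | intermediate
8 | formaldehyde (as paraformaldehyde) | C=O | starting material
9 | lithium acetylide of 7 (not isolated) | CC(C)(C)[Si](C)(C)OC[C@@H]1O[C@]1(C)CCC#C[Li] | intermediate
10 | epoxy propargylic alcohol | CC(C)(C)[Si](C)(C)OC[C@@H]1O[C@]1(C)CCC#CCO | intermediate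
11 | (Z)-C8 alkenylstannane (not isolated) | CC(C)(C)[Si](C)(C)OC[C@@H]1O[C@]1(C)CC/C=C(/CO)[Sn](CCCC)(CCCC)CCCC | intermediate
12 | (Z)-2-iodoallylic alcohol | CC(C)(C)[Si](C)(C)OC[C@@H]1O[C@]1(C)CC/C=C(/CO)I | intermediate
13 | TBS/TBDPS bis-silyl ether | CC(C)(C)[Si](C)(C)OC[C@@H]1O[C@]1(C)CC/C=C(/CO[Si](c2ccccc2)(c2ccccc2)C(C)(C)C)I | intermediate
14 | epoxy alcohol with (Z)-iodide | OC[C@@H]1O[C@]1(C)CC/C=C(/CO[Si](c2ccccc2)(c2ccccc2)C(C)(C)C)I | intermediate
15 | west fragment, cis-epoxy aldehyde with (Z)-iodide | O=C[C@@H]1O[C@]1(C)CC/C=C(/CO[Si](c2ccccc2)(c2ccccc2)C(C)(C)C)I | intermediate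
16 | (tert-butyldimethylsilyloxy)acetaldehyde | O=CCO[Si](C)(C)C(C)(C)C | starting material
17 | (Z)-2-butene | C/C=C\C | starting material
18 | (Z)-crotylpotassium (not isolated) | C/C=C\C[K] | intermediate
19 | (Z)-crotyldiisopinocampheylborane, (+)-α-pinene series (not isolated) | C/C=C\CB([C@@H]1C[C@@H]2C[C@H]([C@H]1C)C2(C)C)[C@@H]1C[C@@H]2C[C@H]([C@H]1C)C2(C)C | intermediate
20 | diisopinocampheylborinate ester of 21 (not isolated) | C=C[C@@H](C)[C@H](OB([C@@H]1C[C@@H]2C[C@H]([C@H]1C)C2(C)C)[C@@H]1C[C@@H]2C[C@H]([C@H]1C)C2(C)C)CO[Si](C)(C)C(C)(C)C | intermediate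
21 | (2S,3R)-1-(TBS-oxy)-3-methylpent-4-en-2-ol, syn | C=C[C@@H](C)[C@H](O)CO[Si](C)(C)C(C)(C)C | intermediate
22 | bis-TBS ether | C=C[C@@H](C)[C@H](O[Si](C)(C)C(C)(C)C)CO[Si](C)(C)C(C)(C)C | intermediate
23 | (2S,3R)-2-(TBS-oxy)-3-methylpent-4-en-1-ol | C=C[C@@H](C)[C@H](O[Si](C)(C)C(C)(C)C)CO | intermediate
24 | (2S,3R)-2-(TBS-oxy)-3-methylpent-4-enal | C=C[C@@H](C)[C@H](O[Si](C)(C)C(C)(C)C)C=O | intermediate
25 | diethyl (2-methylpropyl)phosphonate | CCOP(=O)(CC(C)C)OCC | starting material
26 | α-lithiated 25 (not isolated) | CCOP(=O)(OCC)C([Li])C(C)C | intermediate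
27 | β-hydroxyphosphonate | C=C[C@@H](C)[C@H](O[Si](C)(C)C(C)(C)C)C(O)C(C(C)C)P(=O)(OCC)OCC | intermediate
28 | east fragment, α-isopropyl β-ketophosphonate | C=C[C@@H](C)[C@H](O[Si](C)(C)C(C)(C)C)C(=O)C(C(C)C)P(=O)(OCC)OCC | intermediate
29 | open-chain (1E,7Z)-epoxy enone | C=C[C@@H](C)[C@H](O[Si](C)(C)C(C)(C)C)C(=O)/C(C(C)C)=C/[C@@H]1O[C@]1(C)CC/C=C(/CO[Si](c2ccccc2)(c2ccccc2)C(C)(C)C)I | intermediate
30 | open-chain C14 allylic alcohol | C=C[C@@H](C)[C@H](O[Si](C)(C)C(C)(C)C)C(O)/C(C(C)C)=C/[C@@H]1O[C@]1(C)CC/C=C(/CO[Si](c2ccccc2)(c2ccccc2)C(C)(C)C)I | intermediate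
31 | key-step precursor, C14 TES ether | C=C[C@@H](C)[C@H](O[Si](C)(C)C(C)(C)C)C(O[Si](CC)(CC)CC)/C(C(C)C)=C/[C@@H]1O[C@]1(C)CC/C=C(/CO[Si](c2ccccc2)(c2ccccc2)C(C)(C)C)I | intermediate
32 | carbon monoxide | [C-]#[O+] | starting material
33 | C10 B-alkyl-9-BBN borane (not isolated) | C1CC2CCCC(C1)B2CC[C@@H](C)[C@H](O[Si](C)(C)C(C)(C)C)C(O[Si](CC)(CC)CC)/C(C(C)C)=C/[C@@H]3O[C@]3(C)CC/C=C(/CO[Si](c4ccccc4)(c4ccccc4)C(C)(C)C)I | intermediate
34 | 14-membered macrocyclic Z-enone, C14-OTES | CC(C)/C1=C\[C@@H]2O[C@]2(C)CC/C=C(/CO[Si](c3ccccc3)(c3ccccc3)C(C)(C)C)C(=O)CC[C@@H](C)[C@H](O[Si](C)(C)C(C)(C)C)C1O[Si](CC)(CC)CC | intermediate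
35 | macrocyclic C14 alcohol | CC(C)/C1=C\[C@@H]2O[C@]2(C)CC/C=C(/CO[Si](c3ccccc3)(c3ccccc3)C(C)(C)C)C(=O)CC[C@@H](C)[C@H](O[Si](C)(C)C(C)(C)C)C1O | intermediate
36 | bis-silylated macrocyclic 9,14-dione | CC(C)/C1=C\[C@@H]2O[C@]2(C)CC/C=C(/CO[Si](c3ccccc3)(c3ccccc3)C(C)(C)C)C(=O)CC[C@@H](C)[C@H](O[Si](C)(C)C(C)(C)C)C1=O | intermediate
37 | CNP0251075.1 | CC(C)/C1=C\[C@@H]2O[C@]2(C)CC/C=C(/CO)C(=O)CC[C@@H](C)[C@H](O)C1=O | target

Total step count: 22. Longest linear sequence: 16 steps (steps 1-9 and 16-22, from nerol); the east branch contributes steps 10-15.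

Steps most likely to fail

Step 19 (bears the label). At millimolar dilution the intramolecular transfer of the alkyl group from boron to palladium may be too slow. The acyl-palladium would then be lost by hydrolysis or oligomerisation, CO insertion could be bypassed by direct alkyl-alkenyl coupling, or zerovalent palladium could ionise the vinyl oxirane. The fallback sets out from 31 and returns at 34, using known reactions only. Linear-selective hydroformylation of the terminal vinyl group (Rh(acac)(CO)2, Xantphos, CO/H2, toluene, 50 °C) would give the open-chain C9 aldehyde F1, so C9 is still drawn from CO. Nozaki-Hiyama-Kishi macrocyclisation of the C8 iodide onto this aldehyde (CrCl2, cat. NiCl2, DMF-THF, high dilution) would close the 14-membered ring as the macrocyclic C9 allylic carbinol F2, with retention of the trisubstituted alkene geometry. Dess-Martin oxidation of this carbinol then gives 34.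

Step 16. Addition of the crowded α-isopropyl phosphonate anion may be slow. The E/Z selectivity may also erode or invert, because the isopropyl group competes with the acyl group for the position trans to the oxirane. The fallback sets out from 24 and 15 and returns at 29, replacing the olefination by an aldol/elimination sequence.
- Isobutylmagnesium bromide (THF, −78 °C) adds to 24 to give the isobutyl carbinol F3, and Dess-Martin oxidation gives the isobutyl ketone F4.
- Enolisation on the CH2 side with Bu2BOTf/i-Pr2NEt gives the (Z)-boron enolate, whose chair-type aldol addition to 15 gives the 1,2-syn aldol F5.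
- MsCl/Et3N gives the aldol mesylate F6.
- DBU then induces anti elimination, which from the syn isomer places the acyl group trans to the oxirane and delivers 29.

Step 20. Cleavage of the crowded C14 TES ether may be sluggish, and forcing it risks loss of the neighbouring C13 TBS ether or acid-induced opening of the vinyl oxirane. The fallback sets out from 34 and returns at 36. It replaces hydrolytic deprotection by direct oxidative removal: DDQ in CH2Cl2/pH 7 buffer abstracts hydride from the allylic C14-H of the silyl ether and collapses it straight to the enone. Steps 20 and 21 thus merge, and the detour makes no new compound (F0).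

Further compounds
F1 | step 19 | open-chain C9 aldehyde from hydroformylation of 31 | O=CCC[C@@H](C)[C@H](O[Si](C)(C)C(C)(C)C)C(O[Si](CC)(CC)CC)/C(C(C)C)=C/[C@@H]1O[C@]1(C)CC/C=C(/CO[Si](c2ccccc2)(c2ccccc2)C(C)(C)C)I
F2 | step 19 | macrocyclic C9 allylic carbinol (C9 epimers) | CC(C)/C1=C\[C@@H]2O[C@]2(C)CC/C=C(/CO[Si](c3ccccc3)(c3ccccc3)C(C)(C)C)C(O)CC[C@@H](C)[C@H](O[Si](C)(C)C(C)(C)C)C1O[Si](CC)(CC)CC
F3 | step 16 | isobutyl carbinol (C14 epimers) | C=C[C@@H](C)[C@H](O[Si](C)(C)C(C)(C)C)C(O)CC(C)C
F4 | step 16 | isobutyl ketone | C=C[C@@H](C)[C@H](O[Si](C)(C)C(C)(C)C)C(=O)CC(C)C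
F5 | step 16 | 1,2-syn aldol (C1 and C2 left undefined, absolute sense immaterial) | C=C[C@@H](C)[C@H](O[Si](C)(C)C(C)(C)C)C(=O)C(C(C)C)C(O)[C@@H]1O[C@]1(C)CC/C=C(/CO[Si](c2ccccc2)(c2ccccc2)C(C)(C)C)I
F6 | step 16 | aldol mesylate | C=C[C@@H](C)[C@H](O[Si](C)(C)C(C)(C)C)C(=O)C(C(C)C)C(OS(C)(=O)=O)[C@@H]1O[C@]1(C)CC/C=C(/CO[Si](c2ccccc2)(c2ccccc2)C(C)(C)C)I
F0 | step 20 | none | none
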